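**Strategy.** With the side chain numbered as a hepta-1,6-dien-2-yl group (C1′–C7′), the target is cut at C4′–C5′, between the homoallylic CH2 and the isopropenyl carbinol. C5′ lies too far from ring stereocentre C1 for substrate control, so the union is catalyst-controlled. The precursor is the fully halogenated cyclohexyl acetate bearing a buta-1,3-dien-2-yl group. Its vinyl terminus C3′=C4′ is hydroborated (C2′=C1′ is shielded by quaternary C1), boron is exchanged for zinc, and a chiral titanium bis(sulfonamide) adds the alkyl group to methacrolein, an α-branched enal. One operation forms the bond, sets (R)-C5′ and leaves the C2′ methylene. The C1/C3/C4 triad is set earlier on a slim ethynyl carbinol.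

Key step: step 10

Numbering: ring C1 = carbinol carbon, C3 = CHCl, C4 = C(Br)CH3; side chain C1′(=CH2), C2′, C3′, C4′, C5′(OH), C6′(=C7′H2)CH3.

Assumption: the facial sense of the diammonium catalyst in step 3 with isoprene is inferred by analogy with other dienes, so (S)-BINAM is written and its antipode is used should the (1R)-adduct form.

Step 1
Reactants: 1 2,2-dimethyl-1,3-dioxan-5-one
Product: 2 2,2-dimethyl-4H-1,3-dioxin-5-yl cyclohexanecarboxylate
Conditions: KHMDS, THF, −78 °C; then cyclohexanecarbonyl chloride, −78 → 0 °C
Reagents that add atoms: cyclohexanecarbonyl chloride, O=C(Cl)C1CCCCC1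
Why: Enolate O-acylation: the dissociated potassium enolate of the dioxanone reacts with the hard acyl chloride at oxygen to give the enol ester, and no stereocentre is involved.

Step 2
Reactants: 2 2,2-dimethyl-4H-1,3-dioxin-5-yl cyclohexanecarboxylate
Product: 3 1-formylethenyl cyclohexanecarboxylate [2-(cyclohexanecarbonyloxy)acrolein]
Conditions: toluene, 110 °C, BHT (cat.)
Reagents that add atoms: none
Why: Retro-hetero-Diels–Alder cycloreversion of the 4H-1,3-dioxin expels acetone on heating and unmasks the sensitive 2-acyloxy enal under neutral conditions.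

Step 3
Reactants: 3 1-formylethenyl cyclohexanecarboxylate; 4 isoprene
Product: 5 (1S)-1-formyl-4-methylcyclohex-3-en-1-yl cyclohexanecarboxylate
Conditions: (S)-1,1′-binaphthyl-2,2′-diamine (5 mol %), Tf2NH (9.5 mol %), isoprene (excess), EtCN, −60 → −40 °C
Reagents that add atoms: none
Why: Enantioselective Diels–Alder reaction under iminium activation by a chiral primary diammonium salt, a known catalyst class for α-acyloxyacroleins: the methyl group of isoprene directs the "para" orientation and the binaphthyl backbone shields one face of the iminium dienophile, which sets C1 as (S).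

Step 4
Reactants: 5 (1S)-1-formyl-4-methylcyclohex-3-en-1-yl cyclohexanecarboxylate
Product: 7 (1S)-1-ethynyl-4-methylcyclohex-3-en-1-ol, via hydroxy aldehyde 6 (not isolated)
Conditions: K2CO3, MeOH, 0 °C; then dimethyl (1-diazo-2-oxopropyl)phosphonate, 0 °C → rt
Reagents that add atoms: dimethyl (1-diazo-2-oxopropyl)phosphonate, CC(=O)C(=[N+]=[N-])P(=O)(OC)OC
Why: Carbonate-promoted methanolysis, helped by the neighbouring hemiacetal alkoxide, frees the tertiary carbinol, and Ohira–Bestmann (Seyferth–Gilbert) homologation then turns the non-enolisable aldehyde into the alkyne without touching C1.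

Step 5
Reactants: 7 (1S)-1-ethynyl-4-methylcyclohex-3-en-1-ol
Product: 8 (1S,3S,6R)-3-ethynyl-6-methyl-7-oxabicyclo[4.1.0]heptan-3-ol (epoxide cis to the hydroxyl group)
Conditions: VO(acac)2 (3 mol %), t-BuOOH (decane), CH2Cl2, 0 °C → rt
Reagents that add atoms: tert-butyl hydroperoxide, CC(C)(C)OO
Why: Vanadium-catalysed hydroxyl-directed epoxidation of a cyclohex-3-en-1-ol: the metal peroxide bound to the pseudoaxial C1–O delivers oxygen to the alkene face syn to the hydroxyl group, which fixes the faces of C3 and C4 relative to C1 while the alkyne stays inert.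

Step 6
Reactants: 8 (1S,3S,6R)-3-ethynyl-6-methyl-7-oxabicyclo[4.1.0]heptan-3-ol
Product: 9 (1S,3S,6R)-3-ethynyl-6-methyl-7-oxabicyclo[4.1.0]heptan-3-yl acetate
Conditions: Ac2O, Et3N, DMAP (cat.), CH2Cl2, rt
Reagents that add atoms: acetic anhydride, CC(=O)OC(C)=O
Why: DMAP-catalysed acylation of the unhindered propargylic tertiary alcohol; the acetate prevents transannular attack of the C1 oxygen on C4 (7-oxabicyclo[2.2.1]heptane formation) in steps 7 and 8 and removes the acidic proton before step 10.

Step 7
Reactants: 9 (1S,3S,6R)-3-ethynyl-6-methyl-7-oxabicyclo[4.1.0]heptan-3-yl acetate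
Product: 10 (1S,3R,4R)-3-chloro-1-ethynyl-4-hydroxy-4-methylcyclohexyl acetate
Conditions: LiCl (excess), AcOH, THF, 25 → 45 °C
Reagents that add atoms: lithium chloride, [Li+].[Cl-]
Why: Nucleophilic (SN2) epoxide opening to a chlorohydrin under weakly acidic lithium halide conditions: chloride attacks the less substituted C3 with inversion along the trans-diaxial (Fürst–Plattner) path of the half-chair that places the slim ethynyl group axial, which sets C3 as (R) and leaves the C4–O bond untouched.

Step 8
Reactants: 10 (1S,3R,4R)-3-chloro-1-ethynyl-4-hydroxy-4-methylcyclohexyl acetate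
Product: 11 (1S,3R,4R)-4-bromo-3-chloro-1-ethynyl-4-methylcyclohexyl acetate
Conditions: Me3SiBr, CH2Cl2, −20 → 0 °C, dark
Reagents that add atoms: bromotrimethylsilane, C[Si](C)(C)Br
Why: Deoxybromination of a tertiary alcohol with bromotrimethylsilane (SN1 with neighbouring-halogen control): ionisation of the activated axial C4–O bond anti to the axial C3–Cl gives the same chlorine-bridged tertiary cation as electrophilic chlorination of a 1-methylcyclohexene, which bromide captures at C4 anti to chlorine, so that C4 keeps its configuration (R, trans bromochloride), while the acetate at the ethynyl-deactivated C1 is not ionised.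

Step 9
Reactants: 11 (1S,3R,4R)-4-bromo-3-chloro-1-ethynyl-4-methylcyclohexyl acetate
Product: 12 (1S,3R,4R)-4-bromo-1-(buta-1,3-dien-2-yl)-3-chloro-4-methylcyclohexyl acetate
Conditions: ethylene (1–4 bar), Grubbs second-generation catalyst (5 mol %), CH2Cl2, 25–40 °C
Reagents that add atoms: ethylene, C=C
Why: Ethylene–alkyne cross (enyne) metathesis converts the terminal propargylic acetate into the 2-substituted 1,3-diene under neutral conditions that leave both halides and all three stereocentres untouched.

Step 10
Reactants: 12 (1S,3R,4R)-4-bromo-1-(buta-1,3-dien-2-yl)-3-chloro-4-methylcyclohexyl acetate; 13 methacrolein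
Product: 17 (1S,3R,4R)-4-bromo-3-chloro-1-[(5R)-5-hydroxy-6-methylhepta-1,6-dien-2-yl]-4-methylcyclohexyl acetate, via diethyl(alkyl)borane 14 (not isolated), via dialkylzinc 15 (not isolated), via mixed silylmethylzinc 16 (not isolated)
Conditions: (i) Et2BH (from Et3B/BH3·SMe2), Et2O, 0 °C → rt; (ii) Et2Zn (neat), 0 °C, then high vacuum; (iii) (Me3SiCH2)2Zn, toluene; (iv) 13, Ti(OiPr)4, (1S,2S)-1,2-bis(trifluoromethanesulfonamido)cyclohexane (8 mol %), toluene, −20 °C, argon; cold 1 M HCl
Reagents that add atoms: none
Why: Diethylborane adds anti-Markovnikov to the monosubstituted C3′=C4′ bond of the 2-substituted diene, because C2′=C1′ is 1,1-disubstituted and flanked by the fully substituted ring carbon C1, so boron ends on C4′ and the C2′ methylene of the target is left in place. Boron–zinc exchange with Et2Zn is driven by removal of volatile Et3B, and comproportionation with (Me3SiCH2)2Zn gives a mixed reagent whose silylmethyl group does not transfer, so each ring fragment can be delivered. The titanium complex of the (1S,2S)-bis(triflamide) binds methacrolein and passes the alkyl group to its Re face in a 1,2-addition; the closest known reaction type is the catalytic asymmetric addition of functionalised dialkylzincs, made by hydroboration and boron–zinc exchange, to α-branched enals. No ring is closed, and the only new stereocentre, C5′ (R), is set by the ligand alone, since C1, C3 and C4 are too remote to interfere. The step needs 1,2- over 1,4-addition, which titanium activation of C=O and the absence of copper secure. It also needs tolerance of the acetate, the secondary chloride and the tertiary bromide, which rests on the low basicity and nucleophilicity of diorganozincs, the non-polar medium, low temperature, strict exclusion of oxygen, and the β-chlorine that retards ionisation at C4.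

Step 11
Reactants: 17 (1S,3R,4R)-4-bromo-3-chloro-1-[(5R)-5-hydroxy-6-methylhepta-1,6-dien-2-yl]-4-methylcyclohexyl acetate
Product: 18 (1S,3R,4R)-4-bromo-3-chloro-1-[(5R)-5-hydroxy-6-methylhepta-1,6-dien-2-yl]-4-methylcyclohexan-1-ol (target)
Conditions: DIBAL-H, THF/toluene, −78 °C; aq. Rochelle salt
Reagents that add atoms: none
Why: Reductive ester cleavage: hydride attacks only the acetyl carbonyl at −78 °C, the C1–O bond is not broken, no base strong enough for E2 at the tertiary bromide is present, and the ether solvent tempers the Lewis acidity of aluminium toward the halides.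

**Compound list**

1 | 2,2-dimethyl-1,3-dioxan-5-one | CC1(C)OCC(=O)CO1 | starting material
2 | 2,2-dimethyl-4H-1,3-dioxin-5-yl cyclohexanecarboxylate | CC1(C)OCC(OC(=O)C2CCCCC2)=CO1 | intermediate
3 | 1-formylethenyl cyclohexanecarboxylate | C=C(C=O)OC(=O)C1CCCCC1 | intermediate
4 | isoprene | C=CC(C)=C | starting material
5 | (1S)-1-formyl-4-methylcyclohex-3-en-1-yl cyclohexanecarboxylate | O=C[C@]1(OC(=O)C2CCCCC2)CCC(C)=CC1 | intermediate
6 | (1S)-1-hydroxy-4-methylcyclohex-3-ene-1-carbaldehyde | O=C[C@]1(O)CCC(C)=CC1 | intermediate
7 | (1S)-1-ethynyl-4-methylcyclohex-3-en-1-ol | C#C[C@]1(O)CCC(C)=CC1 | intermediate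
8 | (1S,3S,6R)-3-ethynyl-6-methyl-7-oxabicyclo[4.1.0]heptan-3-ol | C#C[C@]1(O)CC[C@@]2(C)O[C@H]2C1 | intermediate
9 | (1S,3S,6R)-3-ethynyl-6-methyl-7-oxabicyclo[4.1.0]heptan-3-yl acetate | C#C[C@]1(OC(C)=O)CC[C@@]2(C)O[C@H]2C1 | intermediate
10 | (1S,3R,4R)-3-chloro-1-ethynyl-4-hydroxy-4-methylcyclohexyl acetate | C#C[C@]1(OC(C)=O)CC[C@@](C)(O)[C@H](Cl)C1 | intermediate
11 | (1S,3R,4R)-4-bromo-3-chloro-1-ethynyl-4-methylcyclohexyl acetate | C#C[C@]1(OC(C)=O)CC[C@@](C)(Br)[C@H](Cl)C1 | intermediate
12 | (1S,3R,4R)-4-bromo-1-(buta-1,3-dien-2-yl)-3-chloro-4-methylcyclohexyl acetate | C=CC(=C)[C@]1(OC(C)=O)CC[C@@](C)(Br)[C@H](Cl)C1 | intermediate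
13 | methacrolein | C=C(C)C=O | starting material
14 | (1S,3R,4R)-4-bromo-3-chloro-1-[4-(diethylboranyl)but-1-en-2-yl]-4-methylcyclohexyl acetate | CCB(CC)CCC(=C)[C@]1(OC(C)=O)CC[C@@](C)(Br)[C@H](Cl)C1 | intermediate
15 | bis{3-[(1S,3R,4R)-1-acetoxy-4-bromo-3-chloro-4-methylcyclohexyl]but-3-en-1-yl}zinc | C=C(CC[Zn]CCC(=C)[C@]1(OC(C)=O)CC[C@@](C)(Br)[C@H](Cl)C1)[C@]1(OC(C)=O)CC[C@@](C)(Br)[C@H](Cl)C1 | intermediate
16 | {3-[(1S,3R,4R)-1-acetoxy-4-bromo-3-chloro-4-methylcyclohexyl]but-3-en-1-yl}[(trimethylsilyl)methyl]zinc | C[Si](C)(C)C[Zn]CCC(=C)[C@]1(OC(C)=O)CC[C@@](C)(Br)[C@H](Cl)C1 | intermediate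
17 | (1S,3R,4R)-4-bromo-3-chloro-1-[(5R)-5-hydroxy-6-methylhepta-1,6-dien-2-yl]-4-methylcyclohexyl acetate | C=C(C)[C@H](O)CCC(=C)[C@]1(OC(C)=O)CC[C@@](C)(Br)[C@H](Cl)C1 | intermediate
18 | (1S,3R,4R)-4-bromo-3-chloro-1-[(5R)-5-hydroxy-6-methylhepta-1,6-dien-2-yl]-4-methylcyclohexan-1-ol | C=C(C)[C@H](O)CCC(=C)[C@]1(O)CC[C@@](C)(Br)[C@H](Cl)C1 | target

Total step count: 11. Longest linear sequence: 11 steps (1 → 18).

**Steps most likely to fail**

1. **Step 10.**
   - What may go wrong: bromine may be lost from C4, through a radical chain started by traces of oxygen or through Lewis-acid ionisation, and the vicinal dihalide then collapses. The boron–zinc exchange may stay incomplete. Ethyl transfer from residual Et2Zn may compete, or facial selectivity at the aldehyde may erode.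
   - Fallback, from 12 back to 17: 12 is hydroborated with 9-BBN-H to the B-alkyl-9-BBN derivative F1. This is coupled with S-ethyl 2-methylprop-2-enethioate under palladium(0)/copper(I) thiophene-2-carboxylate (Liebeskind–Srogl ketone synthesis). The same C4′–C5′ bond forms without zinc or titanium alkyls, giving the isopropenyl ketone F2. Corey–Bakshi–Shibata reduction of F2 with the (S)-methyl oxazaborolidine and catecholborane at −78 °C then sets (R)-C5′ and gives 17.

2. **Step 8.**
   - What may go wrong: the C4 cation may lose a proton instead of being captured. Bromide may enter from the face syn to chlorine if bridging is weak. The propargylic acetate may ionise, or HBr may add to the alkyne.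
   - Fallback, from 10 back to 11: substitution is replaced by elimination–addition. POCl3/pyridine removes the C4 hydroxyl by anti elimination; the C3–H is syn to the leaving group, so no vinyl chloride can arise. This gives the allylic chloride (1S,5R)-5-chloro-1-ethynyl-4-methylcyclohex-3-en-1-yl acetate F3. Dry HBr in CH2Cl2 at −78 °C then adds in the Markovnikov sense, with bromide entering anti to chlorine, to return 11.

3. **Step 7.**
   - What may go wrong: chloride may attack the tertiary C4. The epoxide may rearrange to a ketone under lithium-ion catalysis. The hindered trisubstituted epoxide may simply open too slowly.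
   - Fallback, from 7 back to 10: the epoxide is bypassed. 7 is acetylated directly (Ac2O, Et3N, DMAP) to (1S)-1-ethynyl-4-methylcyclohex-3-en-1-yl acetate F4. Electrophilic chlorohydroxylation with N-chlorosuccinimide in aqueous acetone places chlorine on C3 and water on the tertiary C4 by the Markovnikov rule. The trans-diaxial adduct formed through the ethynyl-axial half-chair is 10, which is separated from its C3/C4 diastereomer by chromatography.

Further compounds
F1 | step 10 | (1S,3R,4R)-1-[4-(9-borabicyclo[3.3.1]nonan-9-yl)but-1-en-2-yl]-4-bromo-3-chloro-4-methylcyclohexyl acetate | C=C(CCB1C2CCCC1CCC2)[C@]3(OC(C)=O)CC[C@@](C)(Br)[C@H](Cl)C3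
F2 | step 10 | (1S,3R,4R)-4-bromo-3-chloro-4-methyl-1-(6-methyl-5-oxohepta-1,6-dien-2-yl)cyclohexyl acetate | C=C(C)C(=O)CCC(=C)[C@]1(OC(C)=O)CC[C@@](C)(Br)[C@H](Cl)C1
F3 | step 8 | (1S,5R)-5-chloro-1-ethynyl-4-methylcyclohex-3-en-1-yl acetate | C#C[C@]1(OC(C)=O)CC=C(C)[C@H](Cl)C1
F4 | step 7 | (1S)-1-ethynyl-4-methylcyclohex-3-en-1-yl acetate | C#C[C@]1(OC(C)=O)CCC(C)=CC1
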